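**Retrosynthetic overview**

- The target is numbered as a spiro[5.5]undecane: C1 = C(CH3)(OH), C3 = CHBr, C5 = C(CH3)2, C6 = spiro carbon, C7=C8, C9 = C(=CHBr), C10, C11. The C3–Br bond goes back to an axial C3 alcohol (Appel, inversion) and the vinyl C–Br bond to a C–SiMe3 bond (bromodesilylation, retention).
- The C3 alcohol comes from a C3 ketone and the C1 carbinol from CH3 addition to a C1 carbonyl. C1=O, the C3 oxygen and the C5 gem-dimethyl group together are the vinylogous ester of dimedone, so ring A is bought.
- Ring B is cut at C6–C7 and C8–C9 in one operation: C7=C8 is (Z)-1,2-dichloroethene, C6 is the α′-enolate carbon of the vinylogous ester, and C9 is an alkenylboronate carbon of a side chain already on C6.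
- Enabling feature: the cis-CH=CH unit C7=C8 of ring B lies between the spiro carbon C6, which is α to C1 (a carbonyl one oxidation level up, so C6 can be an enolate), and the sp2 carbon C9 of the exocyclic bromomethylidene (an alkenyl–metal carbon).
- Ring order: ring A from commercial dimedone ethyl enol ether, ring B in step 4. C6 is set by the chiral palladium catalyst from a racemic precursor (stereoconvergent through the planar enolate), C1 and C3 are relayed from C6 by substrate control, and the alkene geometry comes from a syn-hydroboration.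

Key step: step 4

Assumption: the hand of the chiral ligand in step 4 (and of the chiral reagents in the fallbacks) is written provisionally; the antipode that delivers the (6S) spiro centre would be used.

**Step 1**
Reactants: 1 4-(trimethylsilyl)but-3-yn-1-ol
Product: 2 4-(trimethylsilyl)but-3-yn-1-yl trifluoromethanesulfonate
Conditions: Tf2O, 2,6-lutidine, CH2Cl2, −78 °C; used without purification
Reagents that add atoms: trifluoromethanesulfonic anhydride, O=S(=O)(OS(=O)(=O)C(F)(F)F)C(F)(F)F
Why: Sulfonylation of a primary alcohol at low temperature gives the primary triflate, chosen because it alkylates an enolate at −78 °C, where the E2 loss that plagues homopropargylic halides is slow.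

**Step 2**
Reactants: 3 3-ethoxy-5,5-dimethylcyclohex-2-en-1-one; 2 4-(trimethylsilyl)but-3-yn-1-yl trifluoromethanesulfonate
Product: 5 rac-3-ethoxy-5,5-dimethyl-6-[4-(trimethylsilyl)but-3-yn-1-yl]cyclohex-2-en-1-one, via lithium enolate 4 (not isolated)
Conditions: LiN(iPr)2, THF, −78 °C; then 2, −78 → −30 °C
Reagents that add atoms: none
Why: Stork–Danheiser alkylation: LiN(iPr)2 removes the kinetic α′ proton at C6 and the lithium enolate is C-alkylated by the primary triflate in an SN2 reaction; the new C6 stereocentre is formed racemic, which is of no consequence because it is erased at the enolate stage of step 4.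

**Step 3**
Reactants: 5 rac-3-ethoxy-5,5-dimethyl-6-[4-(trimethylsilyl)but-3-yn-1-yl]cyclohex-2-en-1-one
Product: 6 rac-3-ethoxy-5,5-dimethyl-6-[(3Z)-3-(4,4,5,5-tetramethyl-1,3,2-dioxaborolan-2-yl)-4-(trimethylsilyl)but-3-en-1-yl]cyclohex-2-en-1-one
Conditions: B2pin2, MeOH, CuCl (5 mol%), Xantphos (5 mol%), NaOtBu (10 mol%), THF, 25 °C
Reagents that add atoms: bis(pinacolato)diboron, CC1(C)OB(OC1(C)C)B1OC(C)(C)C(C)(C)O1
Why: Copper-catalysed formal hydroboration of an internal alkynylsilane: the boryl–copper species adds syn with boron on the carbon remote from silicon and copper on the silicon-bearing carbon, and protonation of the C–Cu bond by MeOH with retention leaves B and H cis, which fixes SiMe3 cis to the ring-bearing chain.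

**Step 4**
Reactants: 6 rac-3-ethoxy-5,5-dimethyl-6-[(3Z)-3-(4,4,5,5-tetramethyl-1,3,2-dioxaborolan-2-yl)-4-(trimethylsilyl)but-3-en-1-yl]cyclohex-2-en-1-one; 7 (Z)-1,2-dichloroethene
Product: 10 (6S,9E)-3-ethoxy-5,5-dimethyl-9-[(trimethylsilyl)methylidene]spiro[5.5]undeca-2,7-dien-1-one, via chlorodiene 8 (not isolated), via lithium enolate 9 (not isolated)
Conditions: one flask: first Pd2(dba)3 [tris(dibenzylideneacetone)dipalladium] (2.5 mol%), (S)-2-(dicyclohexylphosphino)-2′-(dimethylamino)-1,1′-binaphthyl (6 mol%), 7 (6 equiv), KOSiMe3, THF, 25 °C; then volatiles removed in vacuo, toluene, LiN(SiMe3)2, 0 → 60 °C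
Reagents that add atoms: none
Why: Proposed new method: zerovalent palladium first inserts into one C–Cl bond of 7 and couples with the alkenylboronate of 6 (Suzuki–Miyaura, retention at both alkenes) to give the (Z)-chlorodiene 8; after the excess of 7 is stripped off, LiN(SiMe3)2 turns C6–H into the planar tetrasubstituted enolate 9 (both enantiomers of 6 converge here), the same catalyst inserts into the remaining (Z)-C–Cl bond, and C–C reductive elimination from the palladium enolate joins C6 to the vinyl carbon. The closest known reactions are the coupling of alkenylboron reagents with (Z)-1,2-dichloroethene, the intramolecular palladium-catalysed alkenylation of ketone enolates, and the enantioselective intermolecular α-vinylation of ketone enolates that builds quaternary centres; their merger in one flask on a vinylogous-ester α′-enolate with an enantioselective spiro closure has not been shown. Ring B closes by attack of the enolate carbon on the alkenyl–palladium end of its own side chain, a six-membered closure through a seven-membered palladacycle in which the cis geometry of the linchpin keeps palladium within reach of C6. The only new stereocentre, the spiro carbon C6, is set by the chiral phosphine on palladium, which selects the enolate face during C–C bond formation. The step needs mono-coupling of 7 (secured by its excess and by the lower reactivity of the chlorodiene toward oxidative addition at 25 °C), retention of both alkene geometries (stereoretentive oxidative addition and transmetalation), and attack at C6 rather than at O, C2 or C4 (only C6 gives a six-membered ring; the others would give eight-membered rings).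

**Step 5**
Reactants: 10 (6S,9E)-3-ethoxy-5,5-dimethyl-9-[(trimethylsilyl)methylidene]spiro[5.5]undeca-2,7-dien-1-one
Product: 12 (1S,6S,9E)-1-hydroxy-1,5,5-trimethyl-9-[(trimethylsilyl)methylidene]spiro[5.5]undec-7-en-3-one, via carbinol 11 (not isolated)
Conditions: MeLi, CeCl3, THF, −78 °C; then aq. oxalic acid (0.1 M), THF, 0 °C
Reagents that add atoms: methyllithium, [Li]C; water, O
Why: Organocerium 1,2-addition to the hindered vinylogous-ester carbonyl followed by general-acid hydrolysis of the enol ether under conditions too mild to ionise the tertiary carbinol (a Stork–Danheiser sequence stopped before dehydration) should give the β-hydroxy ketone, the methyl group entering C1 past the flat C7=C8 arm and away from the C11 methylene and the axial C5 methyl, so that the new C1 centre carries OH on the side of C11.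

**Step 6**
Reactants: 12 (1S,6S,9E)-1-hydroxy-1,5,5-trimethyl-9-[(trimethylsilyl)methylidene]spiro[5.5]undec-7-en-3-one
Product: 13 (1S,3S,6S,9E)-1,5,5-trimethyl-9-[(trimethylsilyl)methylidene]spiro[5.5]undec-7-ene-1,3-diol
Conditions: LiBH(sBu)3, THF, −78 °C
Reagents that add atoms: none
Why: In the favoured chair the C1 hydroxyl and one C5 methyl are axial on the face of the axial trajectory to C3, so the bulky hydride should attack equatorially (substrate control, as in reductions of 3,3,5-trimethylcyclohexanone) and give the axial (3S) alcohol cis to the C1 hydroxyl.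

**Step 7**
Reactants: 13 (1S,3S,6S,9E)-1,5,5-trimethyl-9-[(trimethylsilyl)methylidene]spiro[5.5]undec-7-ene-1,3-diol
Product: 14 (1S,3R,6S,9E)-3-bromo-1,5,5-trimethyl-9-[(trimethylsilyl)methylidene]spiro[5.5]undec-7-en-1-ol
Conditions: CBr4, PPh3, CH2Cl2, 0 → 25 °C
Reagents that add atoms: carbon tetrabromide, BrC(Br)(Br)Br
Why: Appel reaction: the less hindered secondary hydroxyl forms the alkoxyphosphonium salt and bromide displaces it by SN2 with inversion, which converts the axial (3S) alcohol into the equatorial (3R) bromide, while the hindered tertiary C1 hydroxyl stays and, being cis, cannot reach the rear of C3.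

**Step 8**
Reactants: 14 (1S,3R,6S,9E)-3-bromo-1,5,5-trimethyl-9-[(trimethylsilyl)methylidene]spiro[5.5]undec-7-en-1-ol
Product: 15 (1S,3R,6S,9E)-3-bromo-9-(bromomethylidene)-1,5,5-trimethylspiro[5.5]undec-7-en-1-ol
Conditions: NBS, MeCN, 0 °C, dark
Reagents that add atoms: N-bromosuccinimide, O=C1CCC(=O)N1Br
Why: Electrophilic ipso-bromodesilylation of a vinylsilane: bromine adds to the silicon-bearing carbon of the diene to give a β-silyl allylic cation that loses the silyl group after the least-motion rotation, so bromine takes the place of silicon with retention and the (E)-bromomethylidene results.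

**Compound list**

1 | 4-(trimethylsilyl)but-3-yn-1-ol | C[Si](C)(C)C#CCCO | starting material
2 | 4-(trimethylsilyl)but-3-yn-1-yl trifluoromethanesulfonate | C[Si](C)(C)C#CCCOS(=O)(=O)C(F)(F)F | intermediate
3 | 3-ethoxy-5,5-dimethylcyclohex-2-en-1-one (dimedone ethyl enol ether) | CCOC1=CC(=O)CC(C)(C)C1 | starting material
4 | lithium 5-ethoxy-3,3-dimethylcyclohexa-1,5-dien-1-olate (α′-enolate of 3) | CCOC1=CC([O-])=CC(C)(C)C1.[Li+] | intermediate
5 | rac-3-ethoxy-5,5-dimethyl-6-[4-(trimethylsilyl)but-3-yn-1-yl]cyclohex-2-en-1-one | CCOC1=CC(=O)C(CCC#C[Si](C)(C)C)C(C)(C)C1 | intermediate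
6 | rac-3-ethoxy-5,5-dimethyl-6-[(3Z)-3-(4,4,5,5-tetramethyl-1,3,2-dioxaborolan-2-yl)-4-(trimethylsilyl)but-3-en-1-yl]cyclohex-2-en-1-one | CCOC1=CC(=O)C(CC/C(B2OC(C)(C)C(C)(C)O2)=C\[Si](C)(C)C)C(C)(C)C1 | intermediate
7 | (Z)-1,2-dichloroethene | Cl/C=C\Cl | starting material
8 | rac-6-{(3E,5Z)-6-chloro-3-[(trimethylsilyl)methylidene]hex-5-en-1-yl}-3-ethoxy-5,5-dimethylcyclohex-2-en-1-one | CCOC1=CC(=O)C(CC/C(/C=C\Cl)=C\[Si](C)(C)C)C(C)(C)C1 | intermediate
9 | lithium α′-enolate of 8 (enolate C=C between C1 and C6, planar at C6) | CCOC1=CC([O-])=C(CC/C(/C=C\Cl)=C\[Si](C)(C)C)C(C)(C)C1.[Li+] | intermediate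
10 | (6S,9E)-3-ethoxy-5,5-dimethyl-9-[(trimethylsilyl)methylidene]spiro[5.5]undeca-2,7-dien-1-one | CC1(C)CC(OCC)=CC(=O)[C@@]12C=C/C(=C/[Si](C)(C)C)CC2 | intermediate
11 | (1S,6S,9E)-3-ethoxy-1,5,5-trimethyl-9-[(trimethylsilyl)methylidene]spiro[5.5]undeca-2,7-dien-1-ol | CC1(C)CC(OCC)=C[C@](C)(O)[C@@]12C=C/C(=C/[Si](C)(C)C)CC2 | intermediate
12 | (1S,6S,9E)-1-hydroxy-1,5,5-trimethyl-9-[(trimethylsilyl)methylidene]spiro[5.5]undec-7-en-3-one | CC1(C)CC(=O)C[C@](C)(O)[C@@]12C=C/C(=C/[Si](C)(C)C)CC2 | intermediate
13 | (1S,3S,6S,9E)-1,5,5-trimethyl-9-[(trimethylsilyl)methylidene]spiro[5.5]undec-7-ene-1,3-diol | CC1(C)C[C@H](O)C[C@](C)(O)[C@@]12C=C/C(=C/[Si](C)(C)C)CC2 | intermediate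
14 | (1S,3R,6S,9E)-3-bromo-1,5,5-trimethyl-9-[(trimethylsilyl)methylidene]spiro[5.5]undec-7-en-1-ol | CC1(C)C[C@@H](Br)C[C@](C)(O)[C@@]12C=C/C(=C/[Si](C)(C)C)CC2 | intermediate
15 | (1S,3R,6S,9E)-3-bromo-9-(bromomethylidene)-1,5,5-trimethylspiro[5.5]undec-7-en-1-ol | CC1(C)C[C@@H](Br)C[C@](C)(O)[C@@]12C=C/C(=C/Br)CC2 | target

**Step count and risks**

Total step count: 8. Longest linear sequence: 8 steps (1 → 2 → 5 → 6 → 10 → 12 → 13 → 14 → 15).

Steps most likely to fail:

1. Step 4. What may go wrong: slow C–C reductive elimination at the crowded C6 next to the quaternary C5 with competing β-hydride loss from the palladium enolate, base-induced loss of HCl from the (Z)-chlorodiene, or weak enantioface selection. Fallback with known chemistry, setting out from 5 and coming back at 10: the enolate of 5 (LiN(iPr)2, THF, −78 °C) is O-acylated with allyl chloroformate to the allyl enol carbonate F1. Palladium-catalysed enantioselective decarboxylative allylic alkylation (Pd2(dba)3, (R)-tBu-PHOX, toluene, 30 °C) then sets the quaternary centre in the C6-allyl ketone F2. Lemieux–Johnson cleavage of the terminal alkene (OsO4 cat., NaIO4, 2,6-lutidine, dioxane/water) gives the aldehyde F3. A nickel-catalysed reductive alkyne–aldehyde cyclisation (Ni(cod)2 [bis(1,5-cyclooctadiene)nickel], PBu3, Et3B) adds the aldehyde carbon and hydrogen syn across the alkynylsilane and closes ring B as the allylic alcohol F4, with SiMe3 already cis to C10. Dehydration toward C7 with the Burgess reagent gives 10.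

2. Step 5. What may go wrong: ionisation of the tertiary allylic carbinol during enol-ether hydrolysis with loss of water to the transposed enone, or delivery of the methyl group to the wrong carbonyl face. Fallback, setting out from 10 and coming back at 13: after the same organocerium addition, carbinol 11 is treated with aq. HCl so that the Stork–Danheiser transposition runs to completion and gives the enone F5. CBS reduction (oxazaborolidine antipode chosen for the (3S) carbinol, BH3·SMe2) gives the allylic alcohol F6. Hydroxyl-directed epoxidation (VO(acac)2 [vanadyl bis(acetylacetonate)], tBuOOH, CH2Cl2) delivers oxygen to C1 on the face of the C3 hydroxyl and gives the epoxy alcohol F7. NaAlH2(OCH2CH2OMe)2 opens the epoxide at C2 by internal hydride delivery to give diol 13. In this variant the C1 oxygen is placed by the C3 hydroxyl instead of by the facial bias at C1.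

3. Step 8. What may go wrong: capture of the allylic cation at C9 by the C1 hydroxyl across ring B (bridged ether formation), or addition of bromine across the diene in place of ipso substitution. Fallback, setting out from 14 and coming back at 15: the tertiary hydroxyl is masked (Me3SiOTf, 2,6-lutidine, CH2Cl2, −78 °C) as the trimethylsilyl ether F8. Bromodesilylation with NBS in MeCN gives the bromomethylidene silyl ether F9, and aq. citric acid in MeOH removes the O-silyl group to give 15.

**Further compounds**

F1 | step 4 | allyl 5-ethoxy-3,3-dimethyl-2-[4-(trimethylsilyl)but-3-yn-1-yl]cyclohexa-1,5-dien-1-yl carbonate | CCOC1=CC(OC(=O)OCC=C)=C(CCC#C[Si](C)(C)C)C(C)(C)C1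
F2 | step 4 | (6S)-3-ethoxy-5,5-dimethyl-6-(prop-2-en-1-yl)-6-[4-(trimethylsilyl)but-3-yn-1-yl]cyclohex-2-en-1-one | CC1(C)CC(OCC)=CC(=O)[C@@]1(CCC#C[Si](C)(C)C)CC=C
F3 | step 4 | 2-{(1S)-4-ethoxy-2,2-dimethyl-6-oxo-1-[4-(trimethylsilyl)but-3-yn-1-yl]cyclohex-4-en-1-yl}acetaldehyde | CC1(C)CC(OCC)=CC(=O)[C@@]1(CCC#C[Si](C)(C)C)CC=O
F4 | step 4 | (6S,9E)-3-ethoxy-8-hydroxy-5,5-dimethyl-9-[(trimethylsilyl)methylidene]spiro[5.5]undec-2-en-1-one (either C8 epimer) | CC1(C)CC(OCC)=CC(=O)[C@@]12CC(O)/C(=C/[Si](C)(C)C)CC2
F5 | step 5 | (6S,9E)-1,5,5-trimethyl-9-[(trimethylsilyl)methylidene]spiro[5.5]undeca-1,7-dien-3-one | CC1(C)CC(=O)C=C(C)[C@@]12C=C/C(=C/[Si](C)(C)C)CC2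
F6 | step 5 | (3S,6S,9E)-1,5,5-trimethyl-9-[(trimethylsilyl)methylidene]spiro[5.5]undeca-1,7-dien-3-ol | CC1(C)C[C@H](O)C=C(C)[C@@]12C=C/C(=C/[Si](C)(C)C)CC2
F7 | step 5 | (3S,6S,9E)-1,2-epoxy-1,5,5-trimethyl-9-[(trimethylsilyl)methylidene]spiro[5.5]undec-7-en-3-ol, epoxide oxygen cis to the C3 hydroxyl | CC1(C)C[C@H](O)[C@@H]3O[C@]3(C)[C@@]12C=C/C(=C/[Si](C)(C)C)CC2
F8 | step 8 | trimethylsilyl ether of 14 at the C1 oxygen | CC1(C)C[C@@H](Br)C[C@](C)(O[Si](C)(C)C)[C@@]12C=C/C(=C/[Si](C)(C)C)CC2
F9 | step 8 | trimethylsilyl ether of 15 at the C1 oxygen | CC1(C)C[C@@H](Br)C[C@](C)(O[Si](C)(C)C)[C@@]12C=C/C(=C/Br)CC2
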